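**The vessel.** In this closed, stirred flask, crystals of solid substrate lie under a solution that holds no starting material at the start.

solid substrate 0.63 M; free catalyst 0.24 mol%; time 80 s

    free catalyst → spent catalyst (k1 = 8.3 × 10⁻⁴ s⁻¹)
    starting material + free catalyst → free catalyst + target (k2 = 24 M⁻¹ s⁻¹)
    2 starting material → self-condensation product (k3 = 3.3 × 10⁻⁵ M⁻¹ s⁻¹)
    solid substrate ⇌ starting material, rate k4*(cs4 - [starting material]) while solid is left; crystals form when [starting material] > cs4 (cs4 = 0.17 M, k4 = 0.013 s⁻¹)
    starting material → side product (k5 = 0.0015 s⁻¹)

- percent here means solid substrate units held: one self-condensation product counts as two
- for a step with 2 of a species take k times the square, and two of it per event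
- solid substrate is a solid; its amount is given per volume of the solution
- at the start none of the solid substrate is in solution
- starting material means what is dissolved; the solid is not counted in it
- run time (flask): 80 s

- how much target there is at 80 s, in percent of the solid substrate charged
- concentration of starting material in solution at 80 s, in percent of saturation

**Solid supply.** Dissolution can deliver at most 28.1% of the charge by 80 s, less than the charge, so crystals remain throughout this flask.

**Catalytic drain.** The charged free catalyst is 1.51 mM, so starting material goes to target with a pseudo-first-order constant k′ of 0.0363 s⁻¹. Self-condensation, at 2.87 × 10⁻⁶ s⁻¹, is far slower, so I drop it.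

**Balance level.** Three terms scale with [starting material]: k′, the side step and the slowing of dissolution. Together they make 0.0508 s⁻¹. Their reciprocal, 19.7 s, is shorter than the run, so [starting material] settles. It settles at the balance level, the dissolution coefficient times the solubility divided by that sum: 0.0435 M, or 25.6% of saturation. Target then grows at a steady k′ times this level.

**First target.** Counting from the end of the settling time, I get 15.1% of the charge.

**Weak link.** I took the catalyst as charged, but it decays. At mid-run 96.7% of it stands, so k′ becomes 0.0351 s⁻¹. The level becomes 0.0446 M, or 26.2% of saturation, and target 14.9%. I commit to these.

**The forecast.** It gives 14.9% (14.4% to 15.4%) and 26% (25.3% to 26.7%), with this among its grounds: “Dissolution can supply at most about 0.18 M, so solid remains throughout.” It then integrates a balance over the run, whereas my route needs a division and a product.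

**The flask.** The simulation gives 14.9% and 26.0%. At 80.0 s, starting material is made 1.04 times faster than it is used up. Carried forward, k′ times the balance level reckons 20 percentage points more by 160 s, and this flask gains 19 points.

**Richer neighbour.** With 0.6 mol% of free catalyst and the same mid-run decay, k′ is 0.0878 s⁻¹, so I reckon the level in that neighbour at 0.0216 M, or 3.43% of the charge, and target at 21.1%. That neighbour's simulation gives 3.50% of starting material and 21.1% of target.

(The rate constants stand for no real mixture; the flask was simulated.)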